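## Retrosynthetic overview

1. The C11=C12 bond is made last by a Wittig reaction between a C15 enynal carrying the hydroxylated ring and a C25 polyenyl phosphonium salt grown from (R)-α-ionone (ε-ring and C6' bought in), vinylmagnesium bromide and 2,7-dimethylocta-2,4,6-trienedial. The acetylenic partner is the aldehyde, so its 9E enyne, taken from (E)-3-methylpent-2-en-4-yn-1-ol, never passes through an ylide.
2. Only one ring is built, the 3-hydroxy ring. It is closed by forming C3–C4 in a catalyst-controlled type 2 carbonyl-ene cyclization of an acyclic C15 aldehyde (C3 = CHO, C4 = CH2 terminus of an isopropenyl group); the exocyclic alkene is then shifted to C5=C6.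
3. Enabling feature: carbinol C3 is homoallylic to the ring alkene (C3–C4–C5=C6), C5 carries the methyl group that supplies the ene hydrogen, and C5=C6 is tetrasubstituted and conjugated with C7≡C8. All alkene isomers and both C6 epimers from the cyclization therefore drain to the natural position.
4. The aldehyde arises by anionic oxy-Cope rearrangement (quaternary C1, C1–C6 bond) of a dienynol made from 3-methylbut-2-enal, propargyl bromide, AlMe3/I2 and the silylated enynol by Sonogashira coupling.

Key step: step 6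

Remarks on the chemistry:
- (R)-α-Ionone is taken as a purchasable, enantiopure starting material; its stereocentre becomes C6' unchanged.
- The sense of induction of the chromium catalyst in step 6 cannot be predicted with certainty. The ligand enantiomer meant is the one that gives the 1S alcohol; both enantiomers of cis-1-aminoindan-2-ol are commercial, and the choice is to be fixed in a pilot run.
- Locants such as C3, C6 or C6' refer to carotenoid numbering of the target, (3R,6'R)-7,8-didehydro-β,ε-caroten-3-ol (crocoxanthin), all-E.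

## Route

Step 1
Reactants: 1 3-methylbut-2-enal; 2 3-bromoprop-1-yne (propargyl bromide)
Product: 4 6-methylhept-5-en-1-yn-4-ol (racemic), via allenylzinc bromide 3 (not isolated)
Conditions: Zn dust, THF, 0 °C to rt; sat. aq. NH4Cl
Reagents that add atoms: none
Why: Barbier propargylation, in which the allenylzinc bromide formed in the flask should add 1,2 to the enal through an SE2' transition state to give the homopropargylic alcohol; the racemic carbinol centre is erased in step 5.

Step 2
Reactants: 4 6-methylhept-5-en-1-yn-4-ol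
Product: 6 (1E)-1-iodo-2,6-dimethylhepta-1,5-dien-4-ol (racemic), via alkenylalane 5 (not isolated)
Conditions: AlMe3 (3 equiv), Cp2ZrCl2 (0.25 equiv), CH2Cl2, 0 °C to rt; then I2, THF, −30 to 0 °C
Reagents that add atoms: trimethylaluminium C[Al](C)C; iodine II
Why: Zirconium-catalysed carboalumination (Negishi) should add methyl and aluminium syn across the terminal alkyne with methyl at the internal carbon, and iodinolysis with retention then gives the E vinyl iodide, the hydroxyl being carried as its aluminium alkoxide.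

Step 3
Reactants: 7 (2E)-3-methylpent-2-en-4-yn-1-ol
Product: 8 tert-butyldimethyl{[(2E)-3-methylpent-2-en-4-yn-1-yl]oxy}silane
Conditions: TBSCl, imidazole, CH2Cl2, 0 °C to rt
Reagents that add atoms: tert-butyldimethylsilyl chloride CC(C)(C)[Si](C)(C)Cl
Why: Standard silylation of a primary allylic alcohol; the silyl ether should survive KH, the chromium Lewis acid and tert-butoxide.

Step 4
Reactants: 6 (1E)-1-iodo-2,6-dimethylhepta-1,5-dien-4-ol; 8 tert-butyldimethyl{[(2E)-3-methylpent-2-en-4-yn-1-yl]oxy}silane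
Product: 9 (6E,10E)-12-[(tert-butyldimethylsilyl)oxy]-2,6,10-trimethyldodeca-2,6,10-trien-8-yn-4-ol (racemic)
Conditions: PdCl2(PPh3)2 (3 mol%), CuI (6 mol%), Et3N, THF, rt, degassed
Reagents that add atoms: none
Why: Sonogashira coupling of the vinyl iodide with the terminal alkyne should proceed with retention of both alkene geometries and tolerate the free secondary alcohol.

Step 5
Reactants: 9 (6E,10E)-12-[(tert-butyldimethylsilyl)oxy]-2,6,10-trimethyldodeca-2,6,10-trien-8-yn-4-ol
Product: 11 (7E)-9-[(tert-butyldimethylsilyl)oxy]-3,3,7-trimethyl-4-(prop-1-en-2-yl)non-7-en-5-ynal (racemic), via potassium enolate 10 (not isolated)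
Conditions: KH (1.3 equiv), 18-crown-6 (1.3 equiv), THF, 0 to 40 °C; sat. aq. NH4Cl, −78 °C
Reagents that add atoms: none
Why: Anionic oxy-Cope rearrangement, in which the potassium alkoxide of the 1,5-dien-3-ol should undergo a [3,3] shift that joins the Me2C terminus to the enyne CH terminus (quaternary C1, C1–C6 bond) and gives the aldehyde enolate, protonated on work-up; the new propargylic centre is racemic, which step 6 is designed to tolerate.

Step 6
Reactants: 11 (7E)-9-[(tert-butyldimethylsilyl)oxy]-3,3,7-trimethyl-4-(prop-1-en-2-yl)non-7-en-5-ynal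
Product: 12 (1S)-4-{(3E)-5-[(tert-butyldimethylsilyl)oxy]-3-methylpent-3-en-1-yn-1-yl}-3,3-dimethyl-5-methylidenecyclohexan-1-ol (both epimers at the propargylic ring carbon)
Conditions: CrCl(L) (5 mol%; trivalent chromium, L = dianion of the Schiff base from 3-(1-adamantyl)-2-hydroxy-5-methylbenzaldehyde and (1R,2S)-1-aminoindan-2-ol), 4 Å MS, toluene, 0 °C to rt
Reagents that add atoms: none
Why: Proposed new method: the chiral chromium Lewis acid binds the aldehyde oxygen, the CH2 terminus of the isopropenyl group (C4) adds to the carbonyl carbon (C3) through a chair-like six-membered array while a hydrogen of the C5 methyl group passes to oxygen, an asynchronous concerted type 2 carbonyl-ene reaction in which the enophile is tethered to the central carbon of the ene unit. The closest known reactions are the Me2AlCl-promoted cyclization of 5-methylhex-5-enals to 3-methylidenecyclohexanols and the enantioselective carbonyl-ene cyclization of aldehydes tethered to trisubstituted alkenes with chiral chromium Schiff-base and titanium–BINOL Lewis acids (type 1 topology); new are the enantioselective type 2 topology with an all-carbon tether and a substrate that is racemic at the propargylic carbon. The one ring closed is the cyclohexane of the hydroxylated end group, by 6-endo attack of the 1,1-disubstituted alkene (both alkene carbons end up in the ring) on the exocyclic carbonyl, helped by the gem-dimethyl group. The carbinol centre is set by the catalyst, which shields one face of the bound aldehyde; the propargylic centre carries only a slim alkynyl group and is expected to exert little bias, so both enantiomers of 11 should give the same carbinol configuration (1S here, spatially the 3R of the target) and differ only at the carbon that becomes sp2 in step 7. The step needs site selectivity for C4 over the enyne and the silyl ether, which is secured because only C4 can reach the carbonyl through a six-membered transition state that places positive charge on a tertiary carbon, and any alkene isomer formed by hydrogen loss from the methyl group or from C6 converges in step 7.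

Step 7
Reactants: 12 (1S)-4-{(3E)-5-[(tert-butyldimethylsilyl)oxy]-3-methylpent-3-en-1-yn-1-yl}-3,3-dimethyl-5-methylidenecyclohexan-1-ol
Product: 13 (1R)-4-{(3E)-5-[(tert-butyldimethylsilyl)oxy]-3-methylpent-3-en-1-yn-1-yl}-3,5,5-trimethylcyclohex-3-en-1-ol
Conditions: KOtBu (2.2 equiv), THF–DMSO 10:1, −20 to 0 °C; AcOH quench
Reagents that add atoms: none
Why: Base-mediated prototropic shift, in which the allylic and propargylic ring CH is deprotonated and the delocalized anion is reprotonated at the exocyclic CH2, so both epimers should converge on the tetrasubstituted alkene conjugated with the alkyne; the carbinol centre is untouched and its descriptor changes from S to R only because the CIP ranking of the two ring branches changes.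

Step 8
Reactants: 13 (1R)-4-{(3E)-5-[(tert-butyldimethylsilyl)oxy]-3-methylpent-3-en-1-yn-1-yl}-3,5,5-trimethylcyclohex-3-en-1-ol
Product: 14 (1R)-4-[(3E)-5-hydroxy-3-methylpent-3-en-1-yn-1-yl]-3,5,5-trimethylcyclohex-3-en-1-ol
Conditions: TBAF, THF, 0 °C to rt
Reagents that add atoms: none
Why: Fluoride cleavage of the primary silyl ether under conditions that leave the enyne and the carbinol centre alone.

Step 9
Reactants: 14 (1R)-4-[(3E)-5-hydroxy-3-methylpent-3-en-1-yn-1-yl]-3,5,5-trimethylcyclohex-3-en-1-ol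
Product: 15 (2E)-5-[(4R)-4-hydroxy-2,6,6-trimethylcyclohex-1-en-1-yl]-3-methylpent-2-en-4-ynal
Conditions: activated MnO2 (excess), CH2Cl2, rt, dark
Reagents that add atoms: none
Why: MnO2 should oxidize only the allylic primary alcohol, leaving the isolated secondary ring alcohol and the E enyne geometry unchanged.

Step 10
Reactants: 16 (3E)-4-[(1R)-2,6,6-trimethylcyclohex-2-en-1-yl]but-3-en-2-one ((R)-α-ionone); 17 vinylmagnesium bromide
Product: 18 (1E)-3-methyl-1-[(1R)-2,6,6-trimethylcyclohex-2-en-1-yl]penta-1,4-dien-3-ol (both epimers at the carbinol carbon)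
Conditions: CH2=CHMgBr, THF, −20 °C; sat. aq. NH4Cl
Reagents that add atoms: none
Why: Grignard 1,2-addition to the enone carbonyl at low temperature, which should outrun γ-deprotonation and so leave the ring stereocentre intact; the new carbinol centre is lost in step 11.

Step 11
Reactants: 18 (1E)-3-methyl-1-[(1R)-2,6,6-trimethylcyclohex-2-en-1-yl]penta-1,4-dien-3-ol
Product: 19 [(2E,4E)-3-methyl-5-[(1R)-2,6,6-trimethylcyclohex-2-en-1-yl]penta-2,4-dien-1-yl]triphenylphosphonium bromide
Conditions: PPh3·HBr, MeOH, 0 °C to rt; crystallization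
Reagents that add atoms: triphenylphosphine hydrobromide c1ccc(cc1)[PH+](c1ccccc1)c1ccccc1.[Br-]
Why: SN1-type allylic substitution with transposition, in which the tertiary bis-allylic alcohol ionizes and triphenylphosphine attacks the primary terminus of the pentadienyl cation to give the conjugated phosphonium salt, the 2E isomer being secured by crystallization.

Step 12
Reactants: 19 [(2E,4E)-3-methyl-5-[(1R)-2,6,6-trimethylcyclohex-2-en-1-yl]penta-2,4-dien-1-yl]triphenylphosphonium bromide; 20 (2E,4E,6E)-2,7-dimethylocta-2,4,6-trienedial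
Product: 23 (2E,4E,6E,8E,10E,12E)-2,7,11-trimethyl-13-[(1R)-2,6,6-trimethylcyclohex-2-en-1-yl]trideca-2,4,6,8,10,12-hexaenal, via phosphorus ylide 21 (not isolated), via 8Z aldehyde 22 (not isolated)
Conditions: NaOMe, MeOH–CH2Cl2, 0 °C to rt, 20 in excess (2 equiv); then heptane, 80 °C, dark
Reagents that add atoms: none
Why: Wittig olefination of one aldehyde group of the symmetrical dialdehyde (used in excess to favour mono-condensation) by the semi-stabilized ylide, the E/Z mixture at the new bond being relaxed thermally to the all-E aldehyde.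

Step 13
Reactants: 23 (2E,4E,6E,8E,10E,12E)-2,7,11-trimethyl-13-[(1R)-2,6,6-trimethylcyclohex-2-en-1-yl]trideca-2,4,6,8,10,12-hexaenal
Product: 24 (2E,4E,6E,8E,10E,12E)-2,7,11-trimethyl-13-[(1R)-2,6,6-trimethylcyclohex-2-en-1-yl]trideca-2,4,6,8,10,12-hexaen-1-ol
Conditions: NaBH4, MeOH–THF, 0 °C
Reagents that add atoms: none
Why: Chemoselective 1,2-reduction of the polyenal by borohydride.

Step 14
Reactants: 24 (2E,4E,6E,8E,10E,12E)-2,7,11-trimethyl-13-[(1R)-2,6,6-trimethylcyclohex-2-en-1-yl]trideca-2,4,6,8,10,12-hexaen-1-ol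
Product: 25 [(2E,4E,6E,8E,10E,12E)-2,7,11-trimethyl-13-[(1R)-2,6,6-trimethylcyclohex-2-en-1-yl]trideca-2,4,6,8,10,12-hexaen-1-yl]triphenylphosphonium bromide
Conditions: PPh3·HBr, MeOH–CH2Cl2, 0 °C to rt, dark
Reagents that add atoms: triphenylphosphine hydrobromide c1ccc(cc1)[PH+](c1ccccc1)c1ccccc1.[Br-]
Why: Conversion of a polyenyl primary allylic alcohol into its phosphonium salt through the delocalized cation, with phosphine attack at the primary terminus as for retinyl-type salts.

Step 15
Reactants: 25 [(2E,4E,6E,8E,10E,12E)-2,7,11-trimethyl-13-[(1R)-2,6,6-trimethylcyclohex-2-en-1-yl]trideca-2,4,6,8,10,12-hexaen-1-yl]triphenylphosphonium bromide; 15 (2E)-5-[(4R)-4-hydroxy-2,6,6-trimethylcyclohex-1-en-1-yl]-3-methylpent-2-en-4-ynal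
Product: 28 (3R,6'R)-7,8-didehydro-β,ε-caroten-3-ol (crocoxanthin, all-E), via phosphorus ylide 26 (not isolated), via 11Z isomer 27 (not isolated)
Conditions: NaOMe, MeOH–CH2Cl2, 0 °C to rt; then heptane, 70 °C, dark, N2; crystallization
Reagents that add atoms: none
Why: Wittig olefination forms C11=C12 with the free hydroxyl tolerated, the 9E enyne being held because the acetylenic partner is the aldehyde and not the ylide, and the hindered 11Z isomer should relax thermally to the all-E target.

## Compound list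

1 | 3-methylbut-2-enal | CC(C)=CC=O | starting material
2 | 3-bromoprop-1-yne | C#CCBr | starting material
3 | propa-1,2-dien-1-ylzinc bromide (allenylzinc bromide) | C=C=C[Zn]Br | intermediate
4 | 6-methylhept-5-en-1-yn-4-ol (racemic) | CC(C)=CC(O)CC#C | intermediate
5 | dimethylaluminium alkoxide of (1E)-1-(dimethylalumanyl)-2,6-dimethylhepta-1,5-dien-4-ol | CC(C)=CC(O[Al](C)C)C/C(C)=C/[Al](C)C | intermediate
6 | (1E)-1-iodo-2,6-dimethylhepta-1,5-dien-4-ol (racemic) | CC(C)=CC(O)C/C(C)=C/I | intermediate
7 | (2E)-3-methylpent-2-en-4-yn-1-ol | C#C/C(C)=C/CO | starting material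
8 | tert-butyldimethyl{[(2E)-3-methylpent-2-en-4-yn-1-yl]oxy}silane | C#C/C(C)=C/CO[Si](C)(C)C(C)(C)C | intermediate
9 | (6E,10E)-12-[(tert-butyldimethylsilyl)oxy]-2,6,10-trimethyldodeca-2,6,10-trien-8-yn-4-ol (racemic) | CC(C)=CC(O)C/C(C)=C/C#C/C(C)=C/CO[Si](C)(C)C(C)(C)C | intermediate
10 | potassium enolate of aldehyde 11 | [K+].[O-]C=CC(C)(C)C(C#C/C(C)=C/CO[Si](C)(C)C(C)(C)C)C(C)=C | intermediate
11 | (7E)-9-[(tert-butyldimethylsilyl)oxy]-3,3,7-trimethyl-4-(prop-1-en-2-yl)non-7-en-5-ynal (racemic) | C=C(C)C(C#C/C(C)=C/CO[Si](C)(C)C(C)(C)C)C(C)(C)CC=O | intermediate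
12 | (1S)-4-{(3E)-5-[(tert-butyldimethylsilyl)oxy]-3-methylpent-3-en-1-yn-1-yl}-3,3-dimethyl-5-methylidenecyclohexan-1-ol (both epimers at the propargylic ring carbon) | CC(C)(C)[Si](C)(C)OC/C=C(\C)C#CC1C(=C)C[C@@H](O)CC1(C)C | intermediate
13 | (1R)-4-{(3E)-5-[(tert-butyldimethylsilyl)oxy]-3-methylpent-3-en-1-yn-1-yl}-3,5,5-trimethylcyclohex-3-en-1-ol | CC(C)(C)[Si](C)(C)OC/C=C(\C)C#CC1=C(C)C[C@@H](O)CC1(C)C | intermediate
14 | (1R)-4-[(3E)-5-hydroxy-3-methylpent-3-en-1-yn-1-yl]-3,5,5-trimethylcyclohex-3-en-1-ol | OC/C=C(\C)C#CC1=C(C)C[C@@H](O)CC1(C)C | intermediate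
15 | (2E)-5-[(4R)-4-hydroxy-2,6,6-trimethylcyclohex-1-en-1-yl]-3-methylpent-2-en-4-ynal | O=C/C=C(\C)C#CC1=C(C)C[C@@H](O)CC1(C)C | intermediate
16 | (3E)-4-[(1R)-2,6,6-trimethylcyclohex-2-en-1-yl]but-3-en-2-one ((R)-α-ionone) | CC1=CCCC(C)(C)[C@H]1/C=C/C(C)=O | starting material
17 | vinylmagnesium bromide | C=C[Mg]Br | starting material
18 | (1E)-3-methyl-1-[(1R)-2,6,6-trimethylcyclohex-2-en-1-yl]penta-1,4-dien-3-ol (both carbinol epimers) | CC1=CCCC(C)(C)[C@H]1/C=C/C(C)(O)C=C | intermediate
19 | [(2E,4E)-3-methyl-5-[(1R)-2,6,6-trimethylcyclohex-2-en-1-yl]penta-2,4-dien-1-yl]triphenylphosphonium bromide | CC1=CCCC(C)(C)[C@H]1/C=C/C(C)=C/C[P+](c1ccccc1)(c1ccccc1)c1ccccc1.[Br-] | intermediate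
20 | (2E,4E,6E)-2,7-dimethylocta-2,4,6-trienedial | O=C/C(C)=C/C=C/C=C(\C)C=O | starting material
21 | ylide of 19 | CC1=CCCC(C)(C)[C@H]1/C=C/C(C)=C/C=P(c1ccccc1)(c1ccccc1)c1ccccc1 | intermediate
22 | (2E,4E,6E,8Z,10E,12E)-2,7,11-trimethyl-13-[(1R)-2,6,6-trimethylcyclohex-2-en-1-yl]trideca-2,4,6,8,10,12-hexaenal | CC1=CCCC(C)(C)[C@H]1/C=C/C(C)=C/C=C\C(C)=C\C=C\C=C(/C)C=O | intermediate
23 | (2E,4E,6E,8E,10E,12E)-2,7,11-trimethyl-13-[(1R)-2,6,6-trimethylcyclohex-2-en-1-yl]trideca-2,4,6,8,10,12-hexaenal | CC1=CCCC(C)(C)[C@H]1/C=C/C(C)=C/C=C/C(C)=C/C=C/C=C(\C)C=O | intermediate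
24 | (2E,4E,6E,8E,10E,12E)-2,7,11-trimethyl-13-[(1R)-2,6,6-trimethylcyclohex-2-en-1-yl]trideca-2,4,6,8,10,12-hexaen-1-ol | CC1=CCCC(C)(C)[C@H]1/C=C/C(C)=C/C=C/C(C)=C/C=C/C=C(\C)CO | intermediate
25 | [(2E,4E,6E,8E,10E,12E)-2,7,11-trimethyl-13-[(1R)-2,6,6-trimethylcyclohex-2-en-1-yl]trideca-2,4,6,8,10,12-hexaen-1-yl]triphenylphosphonium bromide | CC1=CCCC(C)(C)[C@H]1/C=C/C(C)=C/C=C/C(C)=C/C=C/C=C(\C)C[P+](c1ccccc1)(c1ccccc1)c1ccccc1.[Br-] | intermediate
26 | ylide of 25 | CC1=CCCC(C)(C)[C@H]1/C=C/C(C)=C/C=C/C(C)=C/C=C/C=C(\C)C=P(c1ccccc1)(c1ccccc1)c1ccccc1 | intermediate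
27 | (3R,6'R,11Z)-7,8-didehydro-β,ε-caroten-3-ol | CC1=CCCC(C)(C)[C@H]1/C=C/C(C)=C/C=C/C(C)=C/C=C/C=C(C)/C=C\C=C(/C)C#CC1=C(C)C[C@@H](O)CC1(C)C | intermediate
28 | (3R,6'R)-7,8-didehydro-β,ε-caroten-3-ol (all-E) | CC1=CCCC(C)(C)[C@H]1/C=C/C(C)=C/C=C/C(C)=C/C=C/C=C(C)/C=C/C=C(\C)C#CC1=C(C)C[C@@H](O)CC1(C)C | target

## Step count and risks

Total steps: 15. Longest linear sequence: 9 steps (steps 1, 2, 4, 5, 6, 7, 8, 9, 15).

**Step 6 (proposed new method).** Catalyst control may be incomplete: one enantiomer of 11 may cyclize through a mismatched pathway and erode the enantiomeric purity at the carbinol carbon, or the hindered aldehyde may fail to turn the catalyst over. The fallback uses known chemistry, sets out from 11 and comes back at 13. Me2AlCl (1.2 equiv, CH2Cl2, −78 to 0 °C) should effect the known racemic type 2 ene cyclization to the racemic methylidene alcohol F1. The conditions of step 7 should then give the racemic conjugated enyne alcohol F2. Acylation with (1S)-camphanoyl chloride (pyridine, DMAP) and separation of the two diastereomeric esters by chromatography or crystallization should give the camphanate of the 1R alcohol F3. Methanolysis (K2CO3, MeOH) returns 13.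

**Step 5.** The alkoxide may fragment heterolytically (retro-allylation to the enal and an enyne-stabilized allyl anion) or recombine in a 1,3 sense instead of undergoing the [3,3] shift, and the aldehyde enolate may self-condense on quenching. The fallback replaces the oxy-Cope by a Claisen rearrangement, sets out from 8 and comes back at 11.
- (2E)-3-Iodo-2-methylprop-2-en-1-ol F4 is made from prop-2-yn-1-ol with AlMe3/Cp2ZrCl2 and then I2.
- Sonogashira coupling of F4 with 8 gives (2E,6E)-8-[(tert-butyldimethylsilyl)oxy]-2,6-dimethylocta-2,6-dien-4-yn-1-ol F5.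
- Copper-catalysed O-vinylation with 1-iodo-2-methylprop-1-ene (CuI, 3,4,7,8-tetramethyl-1,10-phenanthroline, Cs2CO3, o-xylene, 120 °C) gives the allyl 2-methylprop-1-enyl ether F6, which should rearrange in the same pot to the α-quaternary aldehyde F7.
- One-carbon homologation with (methoxymethyl)triphenylphosphonium chloride/KHMDS gives the methyl enol ether F8, and mild hydrolysis (oxalic acid, wet THF, rt) gives 11.

**Step 7.** Strong base may carry the isomerization past the conjugated enyne toward allenic isomers, or trigger vinylogous elimination of the silyloxy group from the extended anion. The fallback replaces the anionic shift by addition–elimination, sets out from 12 and comes back at 13. Markovnikov hydrochlorination of the exocyclic alkene (HCl in Et2O, CH2Cl2, −78 °C) should give the tertiary chloride F9. Dehydrochlorination with DBU (toluene, 60 °C) should then remove the propargylic hydrogen preferentially and give 13.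

## Further compounds

F1 | step 6 | 4-{(3E)-5-[(tert-butyldimethylsilyl)oxy]-3-methylpent-3-en-1-yn-1-yl}-3,3-dimethyl-5-methylidenecyclohexan-1-ol (racemic, diastereomer mixture) | CC(C)(C)[Si](C)(C)OC/C=C(\C)C#CC1C(=C)CC(O)CC1(C)C
F2 | step 6 | 4-{(3E)-5-[(tert-butyldimethylsilyl)oxy]-3-methylpent-3-en-1-yn-1-yl}-3,5,5-trimethylcyclohex-3-en-1-ol (racemic) | CC(C)(C)[Si](C)(C)OC/C=C(\C)C#CC1=C(C)CC(O)CC1(C)C
F3 | step 6 | (1R)-4-{(3E)-5-[(tert-butyldimethylsilyl)oxy]-3-methylpent-3-en-1-yn-1-yl}-3,5,5-trimethylcyclohex-3-en-1-yl (1S,4R)-4,7,7-trimethyl-3-oxo-2-oxabicyclo[2.2.1]heptane-1-carboxylate | CC(C)(C)[Si](C)(C)OC/C=C(\C)C#CC1=C(C)C[C@@H](OC(=O)[C@@]23CC[C@@](C)(C(=O)O2)C3(C)C)CC1(C)C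
F4 | step 5 | (2E)-3-iodo-2-methylprop-2-en-1-ol | OC/C(C)=C/I
F5 | step 5 | (2E,6E)-8-[(tert-butyldimethylsilyl)oxy]-2,6-dimethylocta-2,6-dien-4-yn-1-ol | OC/C(C)=C/C#C/C(C)=C/CO[Si](C)(C)C(C)(C)C
F6 | step 5 | tert-butyldimethyl{[(2E,6E)-3,7-dimethyl-8-[(2-methylprop-1-en-1-yl)oxy]octa-2,6-dien-4-yn-1-yl]oxy}silane | CC(C)=COC/C(C)=C/C#C/C(C)=C/CO[Si](C)(C)C(C)(C)C
F7 | step 5 | (6E)-8-[(tert-butyldimethylsilyl)oxy]-2,2,6-trimethyl-3-(prop-1-en-2-yl)oct-6-en-4-ynal (racemic) | C=C(C)C(C#C/C(C)=C/CO[Si](C)(C)C(C)(C)C)C(C)(C)C=O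
F8 | step 5 | tert-butyl{[(2E)-9-methoxy-3,7,7-trimethyl-6-(prop-1-en-2-yl)nona-2,8-dien-4-yn-1-yl]oxy}dimethylsilane (racemic, enol ether E/Z mixture) | C=C(C)C(C#C/C(C)=C/CO[Si](C)(C)C(C)(C)C)C(C)(C)C=COC
F9 | step 7 | (1S)-5-chloro-4-{(3E)-5-[(tert-butyldimethylsilyl)oxy]-3-methylpent-3-en-1-yn-1-yl}-3,3,5-trimethylcyclohexan-1-ol (diastereomer mixture) | CC(C)(C)[Si](C)(C)OC/C=C(\C)C#CC1C(C)(Cl)C[C@@H](O)CC1(C)C
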